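## Retrosynthetic overview

- The seven-membered ring D is opened at the bond between its CH(2,4-dihydroxyphenyl) carbon and the resorcinol ring (Friedel–Crafts retron), which reveals an (E)-stilbene on the central benzene ring A.
- Enabling feature: after this cut, ring A carries two identical trans-(2R,3R)-2-(4-hydroxyphenyl)-3-(3,5-dihydroxyphenyl)-2,3-dihydrofuran rings B and C, related by a twofold axis through the ring-A C–H carbon and the stilbene-bearing carbon. Each furan is one aryl C–O bond plus one aryl C–C bond on adjacent ring-A carbons.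
- Key disconnection: both furans at once, by twofold insertion of a ring-A bis-aryne into a benzylic C–O bond of an enantiopure (S,S)-stilbene oxide. The bis-aryne comes from 5-chlororesorcinol, whose two phenol oxygens leave as triflate; the chlorine steers the aryne regiochemistry and later becomes the stilbene by Suzuki–Miyaura coupling.
- Order of ring formation: rings B and C together (step 7), ring D last (step 13), in the same acid treatment that removes all methoxymethyl (MOM) groups.

Key step: step 7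

Assumption: 5-chlororesorcinol, diethyl (4-hydroxybenzyl)phosphonate, bis[(pinacolato)boryl]methane and the L-fructose-derived enantiomer of the Shi ketone are treated as purchasable.

## Route

Step 1
Reactants: 1 5-chlororesorcinol (5-chlorobenzene-1,3-diol)
Product: 2 4,6-dibromo-5-chlorobenzene-1,3-diol
Conditions: NBS (2.05 equiv), MeCN, −20 °C to rt
Reagents that add atoms: N-bromosuccinimide, O=C1CCC(=O)N1Br
Why: electrophilic aromatic bromination, in which C4 and C6 are each para to one hydroxyl and ortho to the other while C2 is only ortho,ortho-activated, so the 4,6-dibromide should form as it does from resorcinol itself.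

Step 2
Reactants: 2 4,6-dibromo-5-chlorobenzene-1,3-diol
Product: 5 5-chloro-4,6-bis(trimethylsilyl)-1,3-phenylene bis(trifluoromethanesulfonate), via bis(trimethylsilyl) ether 3 (not isolated), via dilithium C-silyl bis(phenoxide) 4 (not isolated)
Conditions: HMDS, THF, 70 °C; evaporate; n-BuLi (2.2 equiv), THF, −100 to −78 °C; Tf2O (2.5 equiv), −78 °C to rt
Reagents that add atoms: hexamethyldisilazane, C[Si](C)(C)N[Si](C)(C)C; trifluoromethanesulfonic anhydride, O=S(=O)(OS(=O)(=O)C(F)(F)F)C(F)(F)F
Why: O-silylation, bromine–lithium exchange, anionic 1,3 O-to-C silyl shift (retro-Brook rearrangement) and O-triflation in one flask, the standard way from 2-bromophenols to ortho-silylaryl triflates; the ortho-chloroaryllithium should survive at −100 to −78 °C because the intramolecular silyl transfer is fast.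

Step 3
Reactants: 6 3,5-dihydroxybenzaldehyde
Product: 7 3,5-bis(methoxymethoxy)benzaldehyde
Conditions: MOMCl (2.5 equiv), iPr2NEt, CH2Cl2, 0 °C to rt
Reagents that add atoms: chloromethyl methyl ether, COCCl
Why: O-alkylation of both phenols to base-stable, acid-labile acetals that fall in the last step.

Step 4
Reactants: 8 diethyl (4-hydroxybenzyl)phosphonate
Product: 9 diethyl [4-(trifluoromethylsulfonyloxy)benzyl]phosphonate
Conditions: Tf2O, pyridine, CH2Cl2, 0 °C
Reagents that add atoms: trifluoromethanesulfonic anhydride, O=S(=O)(OS(=O)(=O)C(F)(F)F)C(F)(F)F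
Why: O-sulfonylation of the phenol; the triflate is an electron-withdrawing phenol mask that later deactivates its own benzylic epoxide carbon and keeps the epoxide stable.

Step 5
Reactants: 9 diethyl [4-(trifluoromethylsulfonyloxy)benzyl]phosphonate; 7 3,5-bis(methoxymethoxy)benzaldehyde
Product: 10 4-[(E)-2-[3,5-bis(methoxymethoxy)phenyl]ethenyl]phenyl trifluoromethanesulfonate
Conditions: NaH, 15-crown-5 (cat.), THF, 0 °C to rt
Reagents that add atoms: none
Why: Horner–Wadsworth–Emmons olefination of a stabilised benzylic phosphonate anion with an aryl aldehyde, which should give the (E)-stilbene.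

Step 6
Reactants: 10 4-[(E)-2-[3,5-bis(methoxymethoxy)phenyl]ethenyl]phenyl trifluoromethanesulfonate
Product: 11 4-[(2S,3S)-3-[3,5-bis(methoxymethoxy)phenyl]oxiran-2-yl]phenyl trifluoromethanesulfonate
Conditions: L-fructose-derived Shi ketone (30 mol %), Oxone (2KHSO5·KHSO4·K2SO4), K2CO3, Bu4NHSO4, MeCN–dimethoxymethane / aq. Na2B4O7–Na2EDTA buffer, 0 °C
Reagents that add atoms: potassium peroxymonosulfate (active component of Oxone), [K+].[O-]S(=O)(=O)OO
Why: Shi asymmetric epoxidation of an (E)-1,2-diarylethene through the spiro dioxirane transition state; the L-fructose-derived ketone should give the (S,S)-epoxide (the D-fructose ketone gives the R,R sense), so both stereocentres are set by the catalyst.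

Step 7
Reactants: 5 5-chloro-4,6-bis(trimethylsilyl)-1,3-phenylene bis(trifluoromethanesulfonate); 11 4-[(2S,3S)-3-[3,5-bis(methoxymethoxy)phenyl]oxiran-2-yl]phenyl trifluoromethanesulfonate (3 equiv)
Product: 15 (2R,3R,5R,6R)-4-chloro-3,5-bis[3,5-bis(methoxymethoxy)phenyl]-2,6-bis[4-(trifluoromethylsulfonyloxy)phenyl]-2,3,5,6-tetrahydrobenzo[1,2-b:5,4-b']difuran, via aryne 12 (not isolated), via monoannulated silyl triflate 13 (not isolated), via aryne 14 (not isolated)
Conditions: CsF (6 equiv), 18-crown-6, PhMe, 40 °C, slow addition of 5 to 11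
Reagents that add atoms: none
Why: Proposed new method: fluoride removes one trimethylsilyl group of 5 and triflate leaves to give aryne 12, whose carbon remote from chlorine (the aryne is distorted by the ortho C–Cl bond, as in 3-haloarynes) is attacked by the oxirane oxygen of 11; the aryl anion/oxiranium zwitterion then collapses by heterolysis of the benzylic C–O bond at the carbon carrying the 3,5-bis(methoxymethoxy)phenyl group and C–C bond formation to the anionic ring-A carbon, and the sequence repeats through 13 and aryne 14. The closest known reaction types are the insertion of benzyne into a C–O bond of styrene oxide to give a 2,3-dihydrobenzofuran and the aryne-triggered ring opening of cyclic ethers; the twofold use on one benzene ring and the 2,3-diaryloxirane are new. Each dihydrofuran ring (B, then C) closes by ring expansion of the oxiranium from three to five members, the benzylic carbon shifting from oxygen to the neighbouring carbanionic carbon of ring A by cation–anion recombination within a five-membered array. The O-bearing stereocentre of each ring keeps the configuration of 11 because its C–O bond is never broken, and the carbon stereocentre is formed either with retention inside the ion pair or, through the open benzylic cation, trans to the neighbouring aryl group, so both paths should give the trans-(2R,3R) rings. Three selectivities are needed: oxygen attack at the aryne carbon far from chlorine (secured by the chlorine, which also stabilises the adjacent aryl anion), cleavage of the correct oxirane C–O bond (secured by the para-triflyloxy group, which disfavours positive charge at the other benzylic carbon), and homochiral pairing of the two rings (secured by enantiopure 11, any minor enantiomer being channelled mainly into a separable meso-type diastereomer).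

Step 8
Reactants: 15 (2R,3R,5R,6R)-4-chloro-3,5-bis[3,5-bis(methoxymethoxy)phenyl]-2,6-bis[4-(trifluoromethylsulfonyloxy)phenyl]-2,3,5,6-tetrahydrobenzo[1,2-b:5,4-b']difuran
Product: 16 (2R,3R,5R,6R)-4-chloro-3,5-bis[3,5-bis(methoxymethoxy)phenyl]-2,6-bis(4-hydroxyphenyl)-2,3,5,6-tetrahydrobenzo[1,2-b:5,4-b']difuran
Conditions: Et4NOH (aq.), 1,4-dioxane, rt, then neutral work-up
Reagents that add atoms: none
Why: hydroxide attacks sulfur and cleaves both aryl triflates (S–O scission) at room temperature without touching the acetals, the aryl chloride or the stereocentres.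

Step 9
Reactants: 16 (2R,3R,5R,6R)-4-chloro-3,5-bis[3,5-bis(methoxymethoxy)phenyl]-2,6-bis(4-hydroxyphenyl)-2,3,5,6-tetrahydrobenzo[1,2-b:5,4-b']difuran
Product: 17 (2R,3R,5R,6R)-4-chloro-3,5-bis[3,5-bis(methoxymethoxy)phenyl]-2,6-bis[4-(methoxymethoxy)phenyl]-2,3,5,6-tetrahydrobenzo[1,2-b:5,4-b']difuran
Conditions: MOMCl, iPr2NEt, CH2Cl2, 0 °C to rt
Reagents that add atoms: chloromethyl methyl ether, COCCl
Why: O-alkylation of the two phenols, so that no para-phenoxide (which could open the dihydrofurans by quinone methide formation) is present during the hot basic cross-coupling.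

Step 10
Reactants: 18 2,4-dihydroxybenzaldehyde
Product: 19 2,4-bis(methoxymethoxy)benzaldehyde
Conditions: MOMCl, iPr2NEt, CH2Cl2, 0 to 40 °C
Reagents that add atoms: chloromethyl methyl ether, COCCl
Why: O-alkylation of both phenols (the hydrogen-bonded ortho hydroxyl needs excess reagent and gentle heating).

Step 11
Reactants: 19 2,4-bis(methoxymethoxy)benzaldehyde; 20 bis[(pinacolato)boryl]methane
Product: 21 2-[(E)-2-[2,4-bis(methoxymethoxy)phenyl]ethenyl]-4,4,5,5-tetramethyl-1,3,2-dioxaborolane
Conditions: LiTMP, THF, 0 °C; then 19, −78 °C to rt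
Reagents that add atoms: none
Why: boron-Wittig reaction, in which the lithiated geminal bis(boronate) adds to the aldehyde and a boron–oxygen unit is eliminated syn to give the (E)-alkenylboronate.

Step 12
Reactants: 17 (2R,3R,5R,6R)-4-chloro-3,5-bis[3,5-bis(methoxymethoxy)phenyl]-2,6-bis[4-(methoxymethoxy)phenyl]-2,3,5,6-tetrahydrobenzo[1,2-b:5,4-b']difuran; 21 2-[(E)-2-[2,4-bis(methoxymethoxy)phenyl]ethenyl]-4,4,5,5-tetramethyl-1,3,2-dioxaborolane
Product: 22 (2R,3R,5R,6R)-4-[(E)-2-[2,4-bis(methoxymethoxy)phenyl]ethenyl]-3,5-bis[3,5-bis(methoxymethoxy)phenyl]-2,6-bis[4-(methoxymethoxy)phenyl]-2,3,5,6-tetrahydrobenzo[1,2-b:5,4-b']difuran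
Conditions: Pd(OAc)2 (5 mol %), SPhos (10 mol %), K3PO4, 1,4-dioxane–H2O, 90 °C
Reagents that add atoms: none
Why: Suzuki–Miyaura coupling of a di-ortho-substituted aryl chloride with an alkenylboronate, the bulky electron-rich biarylphosphine enabling oxidative addition to zerovalent palladium, with retention of the alkene geometry.

Step 13
Reactants: 22 (2R,3R,5R,6R)-4-[(E)-2-[2,4-bis(methoxymethoxy)phenyl]ethenyl]-3,5-bis[3,5-bis(methoxymethoxy)phenyl]-2,6-bis[4-(methoxymethoxy)phenyl]-2,3,5,6-tetrahydrobenzo[1,2-b:5,4-b']difuran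
Product: 24 target CNP0154047.1 (all five stereocentres R), via octaphenol stilbene 23 (not isolated)
Conditions: HCl (3 M in MeOH), THF, 0 to 40 °C, under argon
Reagents that add atoms: none
Why: acidic methanolysis removes the eight MOM groups and the stilbene is protonated at the carbon next to ring A to give a benzylic cation stabilised by the 2,4-dihydroxyphenyl ring, which is captured by the ortho carbon of the neighbouring 3,5-dihydroxyphenyl ring (Friedel–Crafts closure of ring D, known under acid for dihydrobenzofuran stilbene dimers of the ε-viniferin type; the two resorcinol rings are symmetry-equivalent and give the same product); the new stereocentre should be set by the adjacent ring-B centre, because attack on the extended s-trans cation puts the aryl group anti to ring A across the CH2–CH bond and cis to the ring-fusion hydrogen, which is the (R) configuration.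

## Compound list

1 | 5-chlororesorcinol | Oc1cc(O)cc(Cl)c1 | starting material
2 | 4,6-dibromo-5-chlorobenzene-1,3-diol | Oc1cc(O)c(Br)c(Cl)c1Br | intermediate
3 | [(4,6-dibromo-5-chloro-1,3-phenylene)bis(oxy)]bis(trimethylsilane) | C[Si](C)(C)Oc1cc(O[Si](C)(C)C)c(Br)c(Cl)c1Br | intermediate
4 | dilithium 5-chloro-4,6-bis(trimethylsilyl)benzene-1,3-diolate | [Li+].[Li+].[O-]c1cc([O-])c([Si](C)(C)C)c(Cl)c1[Si](C)(C)C | intermediate
5 | 5-chloro-4,6-bis(trimethylsilyl)-1,3-phenylene bis(trifluoromethanesulfonate) | C[Si](C)(C)c1c(OS(=O)(=O)C(F)(F)F)cc(OS(=O)(=O)C(F)(F)F)c([Si](C)(C)C)c1Cl | intermediate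
6 | 3,5-dihydroxybenzaldehyde | O=Cc1cc(O)cc(O)c1 | starting material
7 | 3,5-bis(methoxymethoxy)benzaldehyde | O=Cc1cc(OCOC)cc(OCOC)c1 | intermediate
8 | diethyl (4-hydroxybenzyl)phosphonate | CCOP(=O)(Cc1ccc(O)cc1)OCC | starting material
9 | diethyl [4-(trifluoromethylsulfonyloxy)benzyl]phosphonate | CCOP(=O)(Cc1ccc(OS(=O)(=O)C(F)(F)F)cc1)OCC | intermediate
10 | 4-[(E)-2-[3,5-bis(methoxymethoxy)phenyl]ethenyl]phenyl trifluoromethanesulfonate | COCOc1cc(/C=C/c2ccc(OS(=O)(=O)C(F)(F)F)cc2)cc(OCOC)c1 | intermediate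
11 | 4-[(2S,3S)-3-[3,5-bis(methoxymethoxy)phenyl]oxiran-2-yl]phenyl trifluoromethanesulfonate | FC(F)(F)S(=O)(=O)Oc1ccc(cc1)[C@@H]1O[C@H]1c1cc(OCOC)cc(OCOC)c1 | intermediate
12 | 3-chloro-5-(trifluoromethylsulfonyloxy)-4-(trimethylsilyl)-1,2-didehydrobenzene (first aryne) | C1#CC(Cl)=C([Si](C)(C)C)C(OS(=O)(=O)C(F)(F)F)=C1 | intermediate
13 | (2R,3R)-4-chloro-3-[3,5-bis(methoxymethoxy)phenyl]-2-[4-(trifluoromethylsulfonyloxy)phenyl]-5-(trimethylsilyl)-2,3-dihydro-1-benzofuran-6-yl trifluoromethanesulfonate | C[Si](C)(C)c1c(OS(=O)(=O)C(F)(F)F)cc2c(c1Cl)[C@@H](c1cc(OCOC)cc(OCOC)c1)[C@H](c1ccc(OS(=O)(=O)C(F)(F)F)cc1)O2 | intermediate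
14 | (2R,3R)-4-chloro-3-[3,5-bis(methoxymethoxy)phenyl]-2-[4-(trifluoromethylsulfonyloxy)phenyl]-5,6-didehydro-2,3-dihydro-1-benzofuran (second aryne) | ClC1=C2[C@@H](c3cc(OCOC)cc(OCOC)c3)[C@H](c3ccc(OS(=O)(=O)C(F)(F)F)cc3)OC2=CC#C1 | intermediate
15 | (2R,3R,5R,6R)-4-chloro-3,5-bis[3,5-bis(methoxymethoxy)phenyl]-2,6-bis[4-(trifluoromethylsulfonyloxy)phenyl]-2,3,5,6-tetrahydrobenzo[1,2-b:5,4-b']difuran | FC(F)(F)S(=O)(=O)Oc1ccc([C@@H]2Oc3cc4c(c(Cl)c3[C@H]2c2cc(OCOC)cc(OCOC)c2)[C@@H](c2cc(OCOC)cc(OCOC)c2)[C@H](c2ccc(OS(=O)(=O)C(F)(F)F)cc2)O4)cc1 | intermediate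
16 | (2R,3R,5R,6R)-4-chloro-3,5-bis[3,5-bis(methoxymethoxy)phenyl]-2,6-bis(4-hydroxyphenyl)-2,3,5,6-tetrahydrobenzo[1,2-b:5,4-b']difuran | Oc1ccc([C@@H]2Oc3cc4c(c(Cl)c3[C@H]2c2cc(OCOC)cc(OCOC)c2)[C@@H](c2cc(OCOC)cc(OCOC)c2)[C@H](c2ccc(O)cc2)O4)cc1 | intermediate
17 | (2R,3R,5R,6R)-4-chloro-3,5-bis[3,5-bis(methoxymethoxy)phenyl]-2,6-bis[4-(methoxymethoxy)phenyl]-2,3,5,6-tetrahydrobenzo[1,2-b:5,4-b']difuran | COCOc1ccc([C@@H]2Oc3cc4c(c(Cl)c3[C@H]2c2cc(OCOC)cc(OCOC)c2)[C@@H](c2cc(OCOC)cc(OCOC)c2)[C@H](c2ccc(OCOC)cc2)O4)cc1 | intermediate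
18 | 2,4-dihydroxybenzaldehyde | O=Cc1ccc(O)cc1O | starting material
19 | 2,4-bis(methoxymethoxy)benzaldehyde | COCOc1ccc(C=O)c(OCOC)c1 | intermediate
20 | bis[(pinacolato)boryl]methane | CC1(C)OB(CB2OC(C)(C)C(C)(C)O2)OC1(C)C | starting material
21 | 2-[(E)-2-[2,4-bis(methoxymethoxy)phenyl]ethenyl]-4,4,5,5-tetramethyl-1,3,2-dioxaborolane | COCOc1ccc(/C=C/B2OC(C)(C)C(C)(C)O2)c(OCOC)c1 | intermediate
22 | (2R,3R,5R,6R)-4-[(E)-2-[2,4-bis(methoxymethoxy)phenyl]ethenyl]-3,5-bis[3,5-bis(methoxymethoxy)phenyl]-2,6-bis[4-(methoxymethoxy)phenyl]-2,3,5,6-tetrahydrobenzo[1,2-b:5,4-b']difuran | COCOc1ccc([C@@H]2Oc3cc4c(c(/C=C/c5ccc(OCOC)cc5OCOC)c3[C@H]2c2cc(OCOC)cc(OCOC)c2)[C@@H](c2cc(OCOC)cc(OCOC)c2)[C@H](c2ccc(OCOC)cc2)O4)cc1 | intermediate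
23 | (2R,3R,5R,6R)-4-[(E)-2-(2,4-dihydroxyphenyl)ethenyl]-3,5-bis(3,5-dihydroxyphenyl)-2,6-bis(4-hydroxyphenyl)-2,3,5,6-tetrahydrobenzo[1,2-b:5,4-b']difuran | Oc1ccc([C@@H]2Oc3cc4c(c(/C=C/c5ccc(O)cc5O)c3[C@H]2c2cc(O)cc(O)c2)[C@@H](c2cc(O)cc(O)c2)[C@H](c2ccc(O)cc2)O4)cc1 | intermediate
24 | CNP0154047.1 (all five stereocentres R) | Oc1ccc([C@@H]2Oc3cc4c5c(c3[C@H]2c2cc(O)cc(O)c2)C[C@H](c2ccc(O)cc2O)c2c(O)cc(O)cc2[C@H]5[C@H](c2ccc(O)cc2)O4)cc1 | target

## Step count and risk

Total steps: 13. Longest linear sequence: 8 (steps 3 or 4, 5, 6, 7, 8, 9, 12, 13).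

Three steps most likely to fail:

1. Step 7 (proposed new method). The zwitterion may not collapse as intended: the oxiranium may open at the wrong benzylic carbon, be intercepted by fluoride, or lose a proton or shift a hydride to give an aryl enol ether, and oxygen may attack the wrong aryne carbon. The fallback uses known reaction types, sets out from 1 and 10 and returns at 15. Stilbene 10 is epoxidised under the conditions of step 6 with the D-fructose-derived Shi ketone to the enantiomeric 4-[(2R,3R)-3-[3,5-bis(methoxymethoxy)phenyl]oxiran-2-yl]phenyl trifluoromethanesulfonate F1. Resorcinol 1 is then alkylated twice with F1 in hexafluoroisopropanol: a Friedel–Crafts opening of the epoxide at the benzylic carbon remote from the triflyloxyphenyl group, para to a hydroxyl of 1 and with inversion. This gives 4,6-bis[(1R,2S)-1-[3,5-bis(methoxymethoxy)phenyl]-2-hydroxy-2-[4-(trifluoromethylsulfonyloxy)phenyl]ethyl]-5-chlorobenzene-1,3-diol F2. Double Mitsunobu cyclodehydration (PPh3, DIAD, THF) closes both dihydrofurans with inversion at the carbinol carbon, and the two inversions together deliver 15.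

2. Step 13. Once the para-hydroxyphenyl groups are free, heterolysis of the benzylic C–O bonds of rings B and C may compete with the closure of ring D and lead to epimerisation and skeletal rearrangement; the facial selectivity at the new stereocentre may also be insufficient. The fallback sets out from 16 and returns at 24. The two phenols of 16 are pivaloylated (PivCl, pyridine, DMAP) instead of being MOM-protected, giving (2R,3R,5R,6R)-4-chloro-3,5-bis[3,5-bis(methoxymethoxy)phenyl]-2,6-bis[4-(pivaloyloxy)phenyl]-2,3,5,6-tetrahydrobenzo[1,2-b:5,4-b']difuran F3. Suzuki–Miyaura coupling with 21 as in step 12 gives the corresponding 4-[(E)-2-[2,4-bis(methoxymethoxy)phenyl]ethenyl] bis(pivalate) F4. Acidic methanolysis then removes the six MOM groups and closes ring D while the electron-poor aryl pivalates hold the dihydrofuran C–O bonds in place, giving the bis(pivalate) of the target F5. Brief treatment with K2CO3 in MeOH at 0 °C under argon cleaves the esters to 24.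

3. Step 2. The ortho-chloroaryllithium may lose lithium chloride, or the second exchange and silyl migration may stay incomplete, so that protonated or monosilylated material results. The fallback sets out from 2 and returns at 5. Diol 2 is converted with isopropyl isocyanate (Et3N, CH2Cl2) into 4,6-dibromo-5-chloro-1,3-phenylene bis(N-isopropylcarbamate) F6. After in situ N-silylation (TBSOTf, TMEDA, Et2O), bromine–lithium exchange with n-BuLi at −100 °C and external quench with Me3SiCl gives 5-chloro-4,6-bis(trimethylsilyl)-1,3-phenylene bis(N-isopropylcarbamate) F7 after aqueous work-up. The carbamates are cleaved with Et2NH and DBU in MeCN, and the phenoxides are triflated in the same flask with PhNTf2 to give 5.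

Further compounds
F1 | step 7 | 4-[(2R,3R)-3-[3,5-bis(methoxymethoxy)phenyl]oxiran-2-yl]phenyl trifluoromethanesulfonate | FC(F)(F)S(=O)(=O)Oc1ccc(cc1)[C@H]1O[C@@H]1c1cc(OCOC)cc(OCOC)c1
F2 | step 7 | 4,6-bis[(1R,2S)-1-[3,5-bis(methoxymethoxy)phenyl]-2-hydroxy-2-[4-(trifluoromethylsulfonyloxy)phenyl]ethyl]-5-chlorobenzene-1,3-diol | Oc1cc(O)c([C@@H](c2cc(OCOC)cc(OCOC)c2)[C@H](O)c2ccc(OS(=O)(=O)C(F)(F)F)cc2)c(Cl)c1[C@@H](c1cc(OCOC)cc(OCOC)c1)[C@H](O)c1ccc(OS(=O)(=O)C(F)(F)F)cc1
F3 | step 13 | (2R,3R,5R,6R)-4-chloro-3,5-bis[3,5-bis(methoxymethoxy)phenyl]-2,6-bis[4-(pivaloyloxy)phenyl]-2,3,5,6-tetrahydrobenzo[1,2-b:5,4-b']difuran | CC(C)(C)C(=O)Oc1ccc([C@@H]2Oc3cc4c(c(Cl)c3[C@H]2c2cc(OCOC)cc(OCOC)c2)[C@@H](c2cc(OCOC)cc(OCOC)c2)[C@H](c2ccc(OC(=O)C(C)(C)C)cc2)O4)cc1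
F4 | step 13 | (2R,3R,5R,6R)-4-[(E)-2-[2,4-bis(methoxymethoxy)phenyl]ethenyl]-3,5-bis[3,5-bis(methoxymethoxy)phenyl]-2,6-bis[4-(pivaloyloxy)phenyl]-2,3,5,6-tetrahydrobenzo[1,2-b:5,4-b']difuran | CC(C)(C)C(=O)Oc1ccc([C@@H]2Oc3cc4c(c(/C=C/c5ccc(OCOC)cc5OCOC)c3[C@H]2c2cc(OCOC)cc(OCOC)c2)[C@@H](c2cc(OCOC)cc(OCOC)c2)[C@H](c2ccc(OC(=O)C(C)(C)C)cc2)O4)cc1
F5 | step 13 | bis(pivalate) of the target at its two 4-hydroxyphenyl groups | CC(C)(C)C(=O)Oc1ccc([C@@H]2Oc3cc4c5c(c3[C@H]2c2cc(O)cc(O)c2)C[C@H](c2ccc(O)cc2O)c2c(O)cc(O)cc2[C@H]5[C@H](c2ccc(OC(=O)C(C)(C)C)cc2)O4)cc1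
F6 | step 2 | 4,6-dibromo-5-chloro-1,3-phenylene bis(N-isopropylcarbamate) | CC(C)NC(=O)Oc1cc(OC(=O)NC(C)C)c(Br)c(Cl)c1Br
F7 | step 2 | 5-chloro-4,6-bis(trimethylsilyl)-1,3-phenylene bis(N-isopropylcarbamate) | CC(C)NC(=O)Oc1cc(OC(=O)NC(C)C)c([Si](C)(C)C)c(Cl)c1[Si](C)(C)C
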